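## Structural features

The target is a 2'-hydroxychalcone whose ring A is also the benzo ring of a 2,2-dimethylchroman: O1, the quaternary C2 with two methyls, the secondary carbinol C3, the benzylic methylene C4, then C4a to C8a, with free hydroxyls on C5 and C7 and an (E)-4-hydroxycinnamoyl group on C8. Ring A is therefore a fully differentiated acylphloroglucinol: of the two oxygens ortho to the acyl-bearing C8, the one on C8a is the pyran oxygen O1 and the one on C7 is a free phenol, while the para oxygen on C5 is free and C6 carries the only ring hydrogen. The single stereocentre, C3 (S), lies between the quaternary C2 and the methylene C4, has no neighbouring centre to relay from, and must be set by a reagent. The fragile parts are the enone (reducible, so hydrogenolytic deprotection is excluded at the end), the 2'-hydroxychalcone as a whole (it closes to a flavanone under mild base, heat or prolonged acid) and the electron-rich ring A (oxidation, over-substitution). The real difficulty is regiochemical: the pyran must be closed on the oxygen ortho to the ketone and not on the para oxygen, and its carbon arm must sit on C4a and not on C6. The feature used is that the C7 hydroxyl and the cinnamoyl group on C8 are the open form of a flavanone; closing them gives the naringenin skeleton, where that oxygen is tied up in ring C, so that after capping the para oxygen only the oxygen destined to become O1 is free beside the carbon arm. One consequence must be respected: while that last phenol is free, opening and re-closing of ring C would exchange the two ortho oxygens and move the side chain, so base and heat are kept away between its introduction and the pyran closure.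

## Logic of the disconnections

**9 to 8.** The O–H bonds on C5 and on ring B are traced back to O–CH2OMe acetals. The acetals keep these phenols silent during a strongly basic step and do not need hydrogen for removal. Nothing is gained in skeleton. The forward cleavage must be mild and short, because the free chalcone can drift back to the closed isomer in acid.

**8 to 7.** The C7 oxygen is reconnected to the β-carbon of the enone (an oxa-Michael bond). This stores the enone and one ortho oxygen in a six-membered ring C, so 7 has no free phenol and no conjugated alkene. The forward opening runs against the usual preference for the closed form. It therefore needs a stoichiometric strong base in an aprotic medium, where the phenoxide is the thermodynamic sink, followed by a fast cold protonation.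

**7 to 6.** The O1–C2 bond is cut, with the C3–O bond kept inside an epoxide. This removes the pyran ring and relocates the stereocentre to an epoxide on a five-carbon side chain. The forward step must open the epoxide at its tertiary carbon (6-endo, not 5-exo) and must use the single free phenol only.

**6 to 5.** Both epoxide C–O bonds are cut back to the trisubstituted olefin. 5 then has no stereocentre that matters, and ketone-catalysed asymmetric epoxidation of such olefins is dependable. The demand is reagent-controlled facial selectivity in the (S) sense and survival of the phenol towards the oxidant.

**5 to 3 and 4.** The aryl–CH2 bond at C6 of the flavanone is cut. A halogen then defines the position of the prenyl group, avoiding the poor site selectivity of direct C-prenylation, and the five carbons come from purchasable 4. The coupling must deliver the linear allyl isomer under base mild enough to leave ring C closed.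

**3 to 2.** The C6–I bond is cut. The free, chelated hydroxyl is the directing element. The iodination must take C6 and not C8, and only once.

**2 to 1.** The two O–CH2OMe bonds on the 7- and 4'-oxygens are cut. 1 already holds every carbon of rings A and B and of the three-carbon bridge, with the acyl group on the right carbon. The protection must leave the chelated hydroxyl untouched.

## Other disconnections considered

**Alternative 1:** The pyran is cut at C3–C4 and O1–C2, after replacing the gem-dimethyl carbon by a lactone carbonyl. In the forward step the ortho-quinone methide A2, made in the flask, would be intercepted by the ammonium enolate that a chiral isothiourea forms from the activated glycolate ester A3. Conjugate addition (C3–C4) and lactonisation with catalyst release (O1–C2) would give dihydrocoumarin A1.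
- In favour: ring and stereocentre arise in one catalytic event from achiral parts. On this point it is better than the chosen plan, which needs an epoxidation and a separate closure.
- Against: the methide carbon of A2 is unsubstituted, so the only stereocentre is the one α to the lactone carbonyl. It would be created at the enolate carbon alone and would stay epimerisable under the basic conditions. Terminal methides of this kind are short-lived and prone to self-condensation.
- Against: A1 lacks both methyls. A double methyl Grignard addition and an acid re-closure would break and re-form the O1–C2 bond the key step had just made.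
- Against: ring A of A1 has no acyl group, and acylation would have to choose between C6 and C8, both flanked by two oxygens. The benzyl ethers could not be removed with hydrogen once the enone exists.
- Comparison: on structure it delivers only the bicyclic core, whereas the chosen plan takes the whole skeleton from one starting material. On mechanism it is the more elegant bond construction but gives the more labile stereocentre. On step economy it would need the annulation, methyl addition, re-closure, acylation, aldol condensation and a non-reductive debenzylation, clearly more than six steps.

**Alternative 2:** Ring A itself is cut at C4a–C8a, C5–C6 and C8–C8a. Heating cyclobutenone A5 with siloxyalkyne A6 would run a four-electron ring opening to a vinylketene, a (2+2) addition to the alkyne, a second ring opening, a six-electron closure and tautomerisation to phenol A4.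
- In favour: the three ring-A oxygens emerge as three different functions, and the free one is the future O1. The choice of phenol is therefore settled by construction and cannot be undone by any flavanone–chalcone equilibration. On this point it is better than the chosen plan.
- In favour: the carbinol enters as a protected diol of secure configuration.
- Against: A6 is a sensitive ynol ether that needs its own multi-step preparation.
- Against: the ethyl ether on C7 is a poor last protecting group, since its cleavage needs a boron trihalide or thiolate that the chalcone and the carbinol would tolerate badly.
- Against: the pyran must still be closed by an O1–C2 bond formation from the diol, the same kind of closure as in the chosen plan (equal there). The cinnamoyl group must still be placed on C8 in competition with C6.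
- Comparison: on structure it solves oxygen differentiation but not acyl placement. On mechanism the pericyclic cascade is reliable but builds what naringenin already contains. On step economy it would be well over ten steps.

**Alternative 3:** The cut is C4–C4a. A Lewis acid would activate the terminal epoxide of aryl ether A8, and the ortho carbon of the electron-rich arene would attack the epoxide methylene to give chromanol A7.
- In favour: the aryl group of A8 is symmetric, so the two ortho carbons are identical and the closure poses no regiochemical question. On this point it is at least the equal of the chosen plan.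
- In favour: the C3–O bond is untouched, so configuration is carried over from the epoxide exactly as in the chosen plan (equal).
- Against: A8 is a tert-alkyl aryl ether with a monosubstituted epoxide. Direct asymmetric epoxidation of terminal olefins is weak, and the allyl ether on the way to it is prone to Claisen rearrangement, so enantiopure A8 is hard to reach.
- Against: under the Lewis acid, attack at the internal epoxide carbon (5-exo) or ionisation of the tertiary aryl ether bond could compete.
- Against: A7 has no acyl group, so the C6/C8 choice, the aldol condensation and a non-hydrogenolytic debenzylation all remain.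
- Comparison: on structure it reaches a simpler bicycle than the chosen plan. On mechanism it forms C–C where the chosen plan forms C–O, with the same stereochemical logic. On step economy it would be longer by the whole chalcone construction.

Key step: step 5

Assumption: (2S)-naringenin is bought as the single enantiomer; its C2 centre may partly epimerise in base without consequence, because it is destroyed in step 6 and only serves to keep 2 to 7 as single diastereomers for analysis.

Assumption: the L-series Shi ketone (1,2:4,5-di-O-isopropylidene-β-L-erythro-2,3-hexodiulo-2,6-pyranose) is bought or made from L-sorbose; by the spiro transition-state model the common D-fructose-derived ketone would lead to the (R)-epoxide and thus to the wrong carbinol.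

Remark: ring C is opened with stoichiometric alkoxide in an aprotic medium and not with dilute aqueous alkali, in which a 6'-alkoxy-2'-hydroxychalcone of this kind would be expected to prefer the closed flavanone.

## Route

**Step 1**
Reactants: 1 (2S)-naringenin
Product: 2 (2S)-naringenin 7,4'-bis(methoxymethyl) ether
Conditions: MOMCl (2.3 equiv), iPr2NEt, CH2Cl2/DMF, 0 °C to rt
Reagents that add atoms: chloromethyl methyl ether, COCCl
Why: Phenol O-alkylation (acetal protection): the 7- and 4'-hydroxyls are acidic and unhindered, whereas the 5-hydroxyl is locked in a hydrogen bond to the C4 carbonyl and should stay free with a small excess of reagent and an amine base.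

**Step 2**
Reactants: 2 (2S)-naringenin 7,4'-bis(methoxymethyl) ether
Product: 3 (2S)-6-iodonaringenin 7,4'-bis(methoxymethyl) ether
Conditions: BnMe3N+ ICl2− (1.05 equiv), CaCO3, CH2Cl2/MeOH, rt, dark
Reagents that add atoms: benzyltrimethylammonium dichloroiodate, C[N+](C)(C)Cc1ccccc1.Cl[I-]Cl
Why: Electrophilic aromatic iodination: in 5-hydroxy-7-alkoxy flavonoids the established pattern with this reagent is substitution ortho to the free chelated hydroxyl (C6) and not at C8, and CaCO3 takes up the HCl that would threaten the acetals. The position should be confirmed by long-range correlation from the chelated OH before going on.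

**Step 3**
Reactants: 3 (2S)-6-iodonaringenin 7,4'-bis(methoxymethyl) ether; 4 prenylboronic acid pinacol ester
Product: 5 (2S)-6-prenylnaringenin 7,4'-bis(methoxymethyl) ether
Conditions: Pd(OAc)2 (5 mol %), tBuXPhos (10 mol %), K3PO4 (aq), THF, 40 °C, degassed
Reagents that add atoms: none
Why: Suzuki–Miyaura coupling of an aryl iodide with an allylic boronate: with a bulky di-tert-butylbiarylphosphine the allylpalladium intermediate should settle on the less hindered primary carbon before reductive elimination, so the linear prenyl arene is expected. Mild temperature, the 5-phenoxide formed in the medium and the capped 4'-oxygen all disfavour enolisation at C3, so ring C should stay closed and the substituent should stay on C6.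

**Step 4**
Reactants: 5 (2S)-6-prenylnaringenin 7,4'-bis(methoxymethyl) ether
Product: 6 (2S)-6-[(S)-epoxyprenyl]naringenin 7,4'-bis(methoxymethyl) ether
Conditions: L-series Shi ketone (3 equiv), Oxone (2KHSO5·KHSO4·K2SO4), NaHCO3, MeCN/aq. Na2EDTA, 0 °C, pH 7–8; crude product through Et3N-deactivated silica
Reagents that add atoms: potassium peroxymonosulfate (active part of Oxone), [K+].[O-]S(=O)(=O)OO
Why: Shi asymmetric epoxidation: the chiral dioxirane transfers oxygen through a spiro transition state, and the L-series ketone should attack the face of the ArCH2CH=CMe2 olefin that gives the (S)-epoxide, the centre that becomes C3 of the chroman; the remote C2 centre of ring C exerts no influence. The near-neutral variant with stoichiometric ketone is chosen so that the chelated phenol stays protonated and is neither oxidised readily nor able to open the new epoxide in the 5-exo sense.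

**Step 5**
Reactants: 6 (2S)-6-[(S)-epoxyprenyl]naringenin 7,4'-bis(methoxymethyl) ether
Product: 7 angular (3S)-hydroxydimethyldihydropyranoflavanone 7,4'-bis(methoxymethyl) ether
Conditions: CSA (10 mol %), dry CH2Cl2, −20 to 0 °C; then Et3N
Reagents that add atoms: none
Why: The sulfonic acid protonates the epoxide oxygen, the C–O bond to the tertiary carbon lengthens because that carbon carries the developing positive charge best, and the 5-hydroxyl oxygen held beside the side chain captures it while the epoxide oxygen stays on the secondary carbon as the new hydroxyl. The closest known reaction type is the acid-catalysed cyclisation of ortho-(2,3-epoxy-3-methylbutyl)phenols to 3-hydroxy-2,2-dimethylchromans, the closure assumed in the biosynthesis of such pyranophenols. The dihydropyran is closed in the 6-endo-tet mode at the tertiary epoxide carbon, against the 5-exo-tet mode at the secondary carbon. No stereocentre is created: the carbinol carbon is the epoxide CH of 6, its C–O bond is not broken, and the carbon attacked bears two identical methyls, so the (S) configuration should be carried over even if the opening has cationic character. The preference for 6-endo is secured by acid catalysis (no phenoxide, which would open 5-exo with inversion) and by the tertiary terminus. The choice of oxygen is secured by the substrate: of the two oxygens flanking the side chain, the one on C7 is an acetal ether and the ring-C oxygen is remote, so only the 5-oxygen can close. Catalytic acid, an aprotic solvent and low temperature are chosen so that the acetal on the 7-oxygen is neither cleaved nor drawn into the opening, and exclusion of water avoids diol formation. Once this bond exists, opening of ring C can no longer exchange the two ortho oxygens.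

**Step 6**
Reactants: 7 angular (3S)-hydroxydimethyldihydropyranoflavanone 7,4'-bis(methoxymethyl) ether
Product: 9 (E)-1-[(3S)-3,5,7-trihydroxy-2,2-dimethylchroman-8-yl]-3-(4-hydroxyphenyl)prop-2-en-1-one, via bis-MOM chalcone 8 (not isolated)
Conditions: KOtBu (3 equiv), THF, 0 °C, Ar; cannulated into HCl/MeOH (ca. 1.5 M) at −20 °C, then rt
Reagents that add atoms: none
Why: E1cB retro-oxa-Michael opening, then acetal methanolysis: the alkoxide deprotonates C3 of ring C, the enolate expels the ring-C aryloxide, and because a phenoxide is a far weaker base than an enolate the aprotic equilibrium should lie wholly on the side of the open (E)-chalcone. Protonation by cold strong acid is faster than re-addition, and the neutral, chelated 2'-hydroxychalcone should re-close only slowly under the mild acid that cleaves both aryl methoxymethyl ethers by transacetalisation.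

## Compound list

1 | (2S)-naringenin, (2S)-5,7-dihydroxy-2-(4-hydroxyphenyl)chroman-4-one | C1[C@H](Oc2cc(O)cc(O)c2C1=O)c1ccc(O)cc1 | starting material
2 | (2S)-5-hydroxy-7-(methoxymethoxy)-2-[4-(methoxymethoxy)phenyl]chroman-4-one | C1[C@H](Oc2cc(OCOC)cc(O)c2C1=O)c1ccc(OCOC)cc1 | intermediate
3 | (2S)-5-hydroxy-6-iodo-7-(methoxymethoxy)-2-[4-(methoxymethoxy)phenyl]chroman-4-one | C1[C@H](Oc2cc(OCOC)c(I)c(O)c2C1=O)c1ccc(OCOC)cc1 | intermediate
4 | prenylboronic acid pinacol ester, 4,4,5,5-tetramethyl-2-(3-methylbut-2-en-1-yl)-1,3,2-dioxaborolane | CC(C)=CCB1OC(C)(C)C(C)(C)O1 | starting material
5 | (2S)-5-hydroxy-7-(methoxymethoxy)-2-[4-(methoxymethoxy)phenyl]-6-(3-methylbut-2-en-1-yl)chroman-4-one | C1[C@H](Oc2cc(OCOC)c(CC=C(C)C)c(O)c2C1=O)c1ccc(OCOC)cc1 | intermediate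
6 | (2S)-6-{[(2S)-3,3-dimethyloxiran-2-yl]methyl}-5-hydroxy-7-(methoxymethoxy)-2-[4-(methoxymethoxy)phenyl]chroman-4-one | C1[C@H](Oc2cc(OCOC)c(C[C@@H]3OC3(C)C)c(O)c2C1=O)c1ccc(OCOC)cc1 | intermediate
7 | (3S,8S)-3-hydroxy-5-(methoxymethoxy)-8-[4-(methoxymethoxy)phenyl]-2,2-dimethyl-3,4,8,9-tetrahydro-2H,10H-pyrano[2,3-f]chromen-10-one (flavanone with a dihydropyran fused through its 5-oxygen and C6) | C1[C@H](Oc2cc(OCOC)c3C[C@H](O)C(C)(C)Oc3c2C1=O)c1ccc(OCOC)cc1 | intermediate
8 | (E)-1-[(3S)-3,7-dihydroxy-5-(methoxymethoxy)-2,2-dimethylchroman-8-yl]-3-[4-(methoxymethoxy)phenyl]prop-2-en-1-one | CC1(C)Oc2c(c(OCOC)cc(O)c2C(=O)/C=C/c2ccc(OCOC)cc2)C[C@@H]1O | intermediate (not isolated)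
9 | (E)-1-[(3S)-3,5,7-trihydroxy-2,2-dimethylchroman-8-yl]-3-(4-hydroxyphenyl)prop-2-en-1-one | CC1(C)Oc2c(c(O)cc(O)c2C(=O)/C=C/c2ccc(O)cc2)C[C@@H]1O | target

## Step count and least certain steps

Total: 6 steps. Longest linear sequence: 6 steps, from 1 to 9 (4 is bought).

**Step 5 (key step).** The activated epoxide may open in the 5-exo sense, or with help from the neighbouring acetal oxygen after partial loss of the acetal, which would close the ring on the wrong oxygen. A hydride shift to a ketone is a further side path. The cause is that the chelated phenol is a weak nucleophile, so these side paths have time to compete. The fallback builds the ring before the stereocentre and sets out from 5. Dehydrogenative cyclisation with DDQ (benzene, warm) can only engage the free phenol and should give the chromene analogue F1. Jacobsen epoxidation with (S,S)-N,N'-bis(3,5-di-tert-butylsalicylidene)-1,2-cyclohexanediaminomanganese chloride, mCPBA and N-methylmorpholine N-oxide at −78 °C should give the (3S,4S)-epoxide F2; the sense of induction is to be checked on a model chromene. Hydrogenolysis of the benzylic C4–O bond (H2, Pd/C, EtOAc, rt) then comes back to the route at 7.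

**Step 3.** Allylic transposition before reductive elimination (branched instead of linear coupling), protodehalogenation of the hindered iodide, or base-induced opening and re-closing of ring C would each spoil the step. The site selectivity of the preceding iodination is also not certain. The fallback avoids halogen and palladium and sets out from 2. Mitsunobu O-allylation of the chelated hydroxyl (allyl alcohol, PPh3, DIAD, THF) gives the 5-O-allyl ether F3. An aromatic Claisen rearrangement (Eu(fod)3, CHCl3, 60 °C, or thermal) can only deliver the allyl group to C6 and gives the 6-allyl phenol F4. Cross-metathesis with 2-methyl-2-butene (second-generation Grubbs catalyst, CH2Cl2, 40 °C) comes back to the route at 5.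

**Step 4.** The dioxirane may oxidise the electron-rich phenolic ring, the phenol may open the new epoxide prematurely in the 5-exo sense, or facial selectivity may be incomplete. The fallback masks the phenol and sets out from 5. Silylation (TBSCl, imidazole, DMAP, DMF, 40 °C) gives the 5-O-silyl ether F5. Shi epoxidation of this non-phenolic substrate under the usual catalytic protocol at pH 10.5 gives the silylated epoxide F6. Buffered fluoride (Bu4NF/AcOH, THF, 0 °C) comes back to the route at 6.

**Step 6.** Ring opening may be incomplete, or the chalcone may drift back to the closed isomer while it is held in acid for the acetal cleavage. The fallback reverses the order so that the chalcone never sees acid, and sets out from 7. Acetal cleavage on the closed form (HCl, MeOH, 45 °C) gives the free triol flavanone F7. Opening in concentrated KOH (aq. EtOH, rt, argon), where the polyphenolate equilibrium should lie on the open side, and pouring onto ice-cold dilute HCl comes back to the route at 9.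

## Further compounds

F1 | step 5 | (8S)-5-(methoxymethoxy)-8-[4-(methoxymethoxy)phenyl]-2,2-dimethyl-8,9-dihydro-2H,10H-pyrano[2,3-f]chromen-10-one (chromene analogue of 7 with a C3=C4 double bond) | C1[C@H](Oc2cc(OCOC)c3C=CC(C)(C)Oc3c2C1=O)c1ccc(OCOC)cc1
F2 | step 5 | (3S,4S)-3,4-epoxide of F1 (oxirane cis-fused to the pyran ring) | C1[C@H](Oc2cc(OCOC)c3[C@@H]4O[C@@H]4C(C)(C)Oc3c2C1=O)c1ccc(OCOC)cc1
F3 | step 3 | (2S)-5-(allyloxy)-7-(methoxymethoxy)-2-[4-(methoxymethoxy)phenyl]chroman-4-one | C1[C@H](Oc2cc(OCOC)cc(OCC=C)c2C1=O)c1ccc(OCOC)cc1
F4 | step 3 | (2S)-6-allyl-5-hydroxy-7-(methoxymethoxy)-2-[4-(methoxymethoxy)phenyl]chroman-4-one | C1[C@H](Oc2cc(OCOC)c(CC=C)c(O)c2C1=O)c1ccc(OCOC)cc1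
F5 | step 4 | 5-O-tert-butyldimethylsilyl ether of 5 | C1[C@H](Oc2cc(OCOC)c(CC=C(C)C)c(O[Si](C)(C)C(C)(C)C)c2C1=O)c1ccc(OCOC)cc1
F6 | step 4 | 5-O-tert-butyldimethylsilyl ether of 6 | C1[C@H](Oc2cc(OCOC)c(C[C@@H]3OC3(C)C)c(O[Si](C)(C)C(C)(C)C)c2C1=O)c1ccc(OCOC)cc1
F7 | step 6 | (3S,8S)-3,5-dihydroxy-8-(4-hydroxyphenyl)-2,2-dimethyl-3,4,8,9-tetrahydro-2H,10H-pyrano[2,3-f]chromen-10-one (7 without its two methoxymethyl groups) | C1[C@H](Oc2cc(O)c3C[C@H](O)C(C)(C)Oc3c2C1=O)c1ccc(O)cc1
A1 | alternative 1 | (S)-3,5,7-tris(benzyloxy)chroman-2-one | O=C1Oc2cc(OCc3ccccc3)cc(OCc3ccccc3)c2C[C@@H]1OCc1ccccc1
A2 | alternative 1 | 3,5-bis(benzyloxy)-6-methylenecyclohexa-2,4-dien-1-one (ortho-quinone methide) | C=C1C(OCc2ccccc2)=CC(OCc2ccccc2)=CC1=O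
A3 | alternative 1 | 4-nitrophenyl 2-(benzyloxy)acetate | O=C(COCc1ccccc1)Oc1ccc(cc1)[N+](=O)[O-]
A4 | alternative 2 | 5-ethoxy-2-{[(4S)-2,2,5,5-tetramethyl-1,3-dioxolan-4-yl]methyl}-3-[(triisopropylsilyl)oxy]phenol | Oc1cc(OCC)cc(O[Si](C(C)C)(C(C)C)C(C)C)c1C[C@@H]1OC(C)(C)OC1(C)C
A5 | alternative 2 | 3-ethoxycyclobut-2-en-1-one | CCOC1=CC(=O)C1
A6 | alternative 2 | triisopropyl({3-[(4S)-2,2,5,5-tetramethyl-1,3-dioxolan-4-yl]prop-1-yn-1-yl}oxy)silane | CC(C)[Si](OC#CC[C@@H]1OC(C)(C)OC1(C)C)(C(C)C)C(C)C
A7 | alternative 3 | (S)-5,7-bis(benzyloxy)-2,2-dimethylchroman-3-ol | CC1(C)Oc2cc(OCc3ccccc3)cc(OCc3ccccc3)c2C[C@@H]1O
A8 | alternative 3 | (S)-2-{2-[3,5-bis(benzyloxy)phenoxy]propan-2-yl}oxirane | CC(C)(Oc1cc(OCc2ccccc2)cc(OCc2ccccc2)c1)[C@@H]1CO1
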